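**Retrosynthetic overview**

1. Target 22 comes from tribenzyl flavone 21 by hydrogenolysis. Ring C of 21 comes from a 6-endo closure of o-hydroxyaryl ynone 19, which is made from bromophenol 14 and alkynyl Weinreb amide 17 (ring B arrives with 17).
2. The pyrrolidine of 14 comes from a one-flask formal [3+2] annulation of aryl N-sulfinyl aldimine 9 with the three-carbon Grignard acetal 10. C2–C3 forms by addition; N–C5 forms by condensation and reduction in the same flask. N-Methylation follows.
3. Enabling feature: pyrrolidine C2 is a methine bonded to N1 and to C8 of ring A, so it is a latent aryl aldimine carbon. C3–C4–C5 is an unbranched, unfunctionalized chain, so one reagent that is nucleophilic at C3 and a masked aldehyde at C5 can deliver it. Ring A is fully substituted at that stage, so no ring carbon competes.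
4. Order of rings: ring A is bought (3,5-bis(benzyloxy)phenol) and then oxygenated, formylated and brominated; the pyrrolidine is closed in step 7; ring C is closed in step 11.

Key step: step 7

Remark: C2 is benzylic and flanked by two ring oxygens, so every step after step 7 is kept at or below 40 °C and free of strong Lewis acids to avoid reversible C2–N heterolysis. Compounds 1, 8, 10 (0.5 M in THF) and 15 are taken as commercial.

**Route**

Step 1
Reactants: 1 3,5-bis(benzyloxy)phenol
Product: 3 2,6-bis(benzyloxy)benzene-1,4-diol, via quinone 2 (not isolated)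
Conditions: (KSO3)2NO (2.2 equiv), KH2PO4, acetone/H2O, 0 °C → rt; then Na2S2O4, EtOAc/H2O, rt
Reagents that add atoms: potassium nitrosodisulfonate (Fremy's salt) [K+].[K+].[O]N(S([O-])(=O)=O)S([O-])(=O)=O
Why: Teuber oxidation, in which two equivalents of the nitroxyl radical oxygenate the free carbon para to the phenol (between the two benzyloxy groups) to the p-quinone, which dithionite should reduce to the hydroquinone without touching the benzyl ethers.

Step 2
Reactants: 3 2,6-bis(benzyloxy)benzene-1,4-diol
Product: 4 2,4-bis(benzyloxy)-3,6-dihydroxybenzaldehyde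
Conditions: MgCl2, Et3N, (CH2O)n, MeCN, 80 °C, argon
Reagents that add atoms: paraformaldehyde (formaldehyde unit) C=O
Why: Casnati–Skattebøl ortho-formylation, in which only the hydroxyl with free ortho positions can deliver formaldehyde through its magnesium phenoxide, and the chelated salicylaldehyde formed should be too deactivated for a second formylation.

Step 3
Reactants: 4 2,4-bis(benzyloxy)-3,6-dihydroxybenzaldehyde
Product: 5 2,4-bis(benzyloxy)-6-hydroxy-3-methoxybenzaldehyde
Conditions: MeI (1.05 equiv), K2CO3, acetone, rt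
Reagents that add atoms: iodomethane CI
Why: Williamson etherification, in which the C6 hydroxyl is held in a hydrogen bond to the aldehyde so that only the C3 hydroxyl between the two benzyloxy groups should be methylated, as in the classical selective methylation of 2,5-dihydroxyaryl carbonyl compounds.

Step 4
Reactants: 5 2,4-bis(benzyloxy)-6-hydroxy-3-methoxybenzaldehyde
Product: 6 2,4-bis(benzyloxy)-5-bromo-6-hydroxy-3-methoxybenzaldehyde
Conditions: NBS, MeCN, 0 °C
Reagents that add atoms: N-bromosuccinimide O=C1CCC(=O)N1Br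
Why: Electrophilic aromatic bromination at the only free ring position, which is ortho to the free hydroxyl and ortho/para to the two benzyloxy groups.

Step 5
Reactants: 6 2,4-bis(benzyloxy)-5-bromo-6-hydroxy-3-methoxybenzaldehyde
Product: 7 2,4-bis(benzyloxy)-5-bromo-3-methoxy-6-[(4-methoxybenzyl)oxy]benzaldehyde
Conditions: 4-methoxybenzyl chloride, K2CO3, n-Bu4NI (cat.), DMF, 50 °C
Reagents that add atoms: 4-methoxybenzyl chloride COc1ccc(CCl)cc1
Why: Williamson etherification gives an acid-labile 4-methoxybenzyl ether that shields the phenol from the Grignard reagent and is shed on purpose in the acid stage of step 7, unlike the benzyl ethers.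

Step 6
Reactants: 7 2,4-bis(benzyloxy)-5-bromo-3-methoxy-6-[(4-methoxybenzyl)oxy]benzaldehyde; 8 2-methylpropane-2-sulfinamide, used as whichever enantiomer delivers the (R)-pyrrolidine in step 7
Product: 9 N-[(E)-{2,4-bis(benzyloxy)-5-bromo-3-methoxy-6-[(4-methoxybenzyl)oxy]phenyl}methylidene]-2-methylpropane-2-sulfinamide
Conditions: Ti(OEt)4 (2 equiv), THF, 60 °C
Reagents that add atoms: none
Why: Ti(OEt)4-mediated condensation of an aldehyde with tert-butanesulfinamide (sulfinimine formation) should give the E-aldimine with the sulfur configuration untouched.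

Step 7
Reactants: 9 the sulfinyl aldimine; 10 [2-(1,3-dioxan-2-yl)ethyl]magnesium bromide
Product: 13 3,5-bis(benzyloxy)-2-bromo-4-methoxy-6-[(2R)-pyrrolidin-2-yl]phenol, via sulfinamide acetal 11 (not isolated), via cyclic imine 12 (not isolated)
Conditions: 10 (1.5 equiv), CH2Cl2/THF, −48 °C → rt; MeOH quench, evaporate with toluene (strips 2-ethyl-1,3-dioxane); TFA/H2O (95:5), Et3SiH (1.5 equiv), 0 °C → rt, 30 min; then Et3SiH (5 equiv), rt, 3 h
Reagents that add atoms: none
Why: The Grignard carbon of 10 adds to the aldimine carbon of 9 (C2–C3 bond) through a six-membered chair transition state with magnesium bound to the sulfinyl oxygen; in wet trifluoroacetic acid the sulfinyl group, the 4-methoxybenzyl ether and the dioxane acetal are then cleaved, the freed primary amine condenses with the freed aldehyde (N–C5 bond) to cyclic imine 12, and Et3SiH reduces its iminium ion to 13. The closest known reaction type is the addition of this acetal Grignard reagent to N-tert-butanesulfinyl aryl aldimines followed by acid/silane reductive cyclization to 2-arylpyrrolidines, run here in one flask. The pyrrolidine closes by 5-exo-trig attack of nitrogen on the aldehyde carbon followed by dehydration and hydride delivery, and C5 is not a stereocentre. C2 is set in the addition by the sulfinyl group, whose tert-butyl group sits equatorial in the chair so that, with the appropriate enantiomer of 9, carbon is delivered to the Re face and gives (R); no later event touches C2. The step needs facial selectivity, which the weakly coordinating solvent and low temperature should secure by keeping the sulfinyl-chelated chair ahead of open transition states guided by the ortho ether oxygens. It also needs chemoselectivity: the aryl bromide is inert to an alkyl Grignard reagent at this temperature, the benzyl ethers should survive the acid stage while the 4-methoxybenzyl ether is lost (trapped as 4-methylanisole), and the excess reagent is stripped before the acid stage so that only the tethered aldehyde meets the amine.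

Step 8
Reactants: 13 3,5-bis(benzyloxy)-2-bromo-4-methoxy-6-[(2R)-pyrrolidin-2-yl]phenol
Product: 14 3,5-bis(benzyloxy)-2-bromo-4-methoxy-6-[(2R)-1-methylpyrrolidin-2-yl]phenol
Conditions: HCHO (37% aq, 1.2 equiv), NaBH(OAc)3, AcOH, 1,2-dichloroethane, rt
Reagents that add atoms: formaldehyde C=O
Why: Reductive amination, in which the secondary amine and formaldehyde give an iminium ion (or its cyclic N,O-acetal with the neighbouring phenol) that the acetoxyborohydride should reduce to the N-methyl amine without touching C2.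

Step 9
Reactants: 15 1-(benzyloxy)-4-ethynylbenzene
Product: 17 3-[4-(benzyloxy)phenyl]-N-methoxy-N-methylprop-2-ynamide, via lithium acetylide 16 (not isolated)
Conditions: n-BuLi, THF, −78 °C; then ClC(O)N(OMe)Me, −78 → 0 °C
Reagents that add atoms: N-methoxy-N-methylcarbamoyl chloride CON(C)C(Cl)=O
Why: Deprotonation of the terminal alkyne and C-acylation of the acetylide by the carbamoyl chloride is an established way to alkynyl Weinreb amides.

Step 10
Reactants: 14 the N-methylpyrrolidinyl bromophenol; 17 the alkynyl Weinreb amide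
Product: 19 1-{2,4-bis(benzyloxy)-6-hydroxy-3-methoxy-5-[(2R)-1-methylpyrrolidin-2-yl]phenyl}-3-[4-(benzyloxy)phenyl]prop-2-yn-1-one, via dilithio species 18 (not isolated)
Conditions: n-BuLi (1.0 equiv) then t-BuLi (2.1 equiv), THF, −78 °C; 17 (1.3 equiv), −78 → −40 °C; aq NH4Cl at −40 °C
Reagents that add atoms: none
Why: Phenol deprotonation followed by bromine–lithium exchange gives an ortho-lithiated phenoxide that adds to the Weinreb amide carbonyl to form a chelated tetrahedral adduct, which collapses to the ynone only on work-up, so neither over-addition nor phenol protection should be needed.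

Step 11
Reactants: 19 the o-hydroxyaryl ynone
Product: 21 5,7-bis(benzyloxy)-2-[4-(benzyloxy)phenyl]-6-methoxy-8-[(2R)-1-methylpyrrolidin-2-yl]-4H-chromen-4-one, via enaminone 20 (not isolated)
Conditions: Et2NH (5 equiv), EtOH, 40 °C
Reagents that add atoms: diethylamine CCNCC (held only in 20; released on ring closure)
Why: Conjugate addition of diethylamine to the ynone gives enaminone 20, whose β-carbon is attacked by the neighbouring phenol in a 6-endo-trig addition–elimination that expels the amine and closes ring C (amine-mediated flavone synthesis from o-hydroxyaryl ynones), which should avoid the 5-exo closure to an aurone.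

Step 12
Reactants: 21 the tribenzyl flavone
Product: 22 5,7-dihydroxy-2-(4-hydroxyphenyl)-6-methoxy-8-[(2R)-1-methylpyrrolidin-2-yl]-4H-chromen-4-one (target)
Conditions: H2 (1 atm), 10% Pd/C, EtOAc/MeOH, rt, stopped at full O-debenzylation
Reagents that add atoms: none
Why: Catalytic hydrogenolysis cleaves the three benzylic C–O bonds under neutral conditions at room temperature, which should leave the methyl ether, the chromone double bond and the unprotonated ring C2–N bond intact, as in debenzylations of phenolic 1-substituted tetrahydroisoquinolines.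

**Compound list**

1 | 3,5-bis(benzyloxy)phenol | Oc1cc(OCc2ccccc2)cc(OCc2ccccc2)c1 | starting material
2 | 2,6-bis(benzyloxy)cyclohexa-2,5-diene-1,4-dione | O=C1C=C(OCc2ccccc2)C(=O)C(OCc2ccccc2)=C1 | intermediate
3 | 2,6-bis(benzyloxy)benzene-1,4-diol | Oc1cc(OCc2ccccc2)c(O)c(OCc2ccccc2)c1 | intermediate
4 | 2,4-bis(benzyloxy)-3,6-dihydroxybenzaldehyde | O=Cc1c(O)cc(OCc2ccccc2)c(O)c1OCc1ccccc1 | intermediate
5 | 2,4-bis(benzyloxy)-6-hydroxy-3-methoxybenzaldehyde | O=Cc1c(O)cc(OCc2ccccc2)c(OC)c1OCc1ccccc1 | intermediate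
6 | 2,4-bis(benzyloxy)-5-bromo-6-hydroxy-3-methoxybenzaldehyde | O=Cc1c(O)c(Br)c(OCc2ccccc2)c(OC)c1OCc1ccccc1 | intermediate
7 | 2,4-bis(benzyloxy)-5-bromo-3-methoxy-6-[(4-methoxybenzyl)oxy]benzaldehyde | O=Cc1c(OCc2ccc(OC)cc2)c(Br)c(OCc2ccccc2)c(OC)c1OCc1ccccc1 | intermediate
8 | 2-methylpropane-2-sulfinamide (one enantiomer; sulfur stereochemistry not shown in 8, 9 and 11) | CC(C)(C)S(=O)N | starting material
9 | N-[(E)-{2,4-bis(benzyloxy)-5-bromo-3-methoxy-6-[(4-methoxybenzyl)oxy]phenyl}methylidene]-2-methylpropane-2-sulfinamide | COc1ccc(COc2c(Br)c(OCc3ccccc3)c(OC)c(OCc3ccccc3)c2/C=N/S(=O)C(C)(C)C)cc1 | intermediate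
10 | [2-(1,3-dioxan-2-yl)ethyl]magnesium bromide | Br[Mg]CCC1OCCCO1 | starting material
11 | N-[(1R)-1-{2,4-bis(benzyloxy)-5-bromo-3-methoxy-6-[(4-methoxybenzyl)oxy]phenyl}-3-(1,3-dioxan-2-yl)propyl]-2-methylpropane-2-sulfinamide | COc1ccc(COc2c(Br)c(OCc3ccccc3)c(OC)c(OCc3ccccc3)c2[C@H](NS(=O)C(C)(C)C)CCC2OCCCO2)cc1 | intermediate
12 | 3,5-bis(benzyloxy)-2-bromo-6-[(2R)-3,4-dihydro-2H-pyrrol-2-yl]-4-methoxyphenol | Oc1c(Br)c(OCc2ccccc2)c(OC)c(OCc2ccccc2)c1[C@H]1CCC=N1 | intermediate
13 | 3,5-bis(benzyloxy)-2-bromo-4-methoxy-6-[(2R)-pyrrolidin-2-yl]phenol | Oc1c(Br)c(OCc2ccccc2)c(OC)c(OCc2ccccc2)c1[C@H]1CCCN1 | intermediate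
14 | 3,5-bis(benzyloxy)-2-bromo-4-methoxy-6-[(2R)-1-methylpyrrolidin-2-yl]phenol | Oc1c(Br)c(OCc2ccccc2)c(OC)c(OCc2ccccc2)c1[C@H]1CCCN1C | intermediate
15 | 1-(benzyloxy)-4-ethynylbenzene | C#Cc1ccc(OCc2ccccc2)cc1 | starting material
16 | lithium [4-(benzyloxy)phenyl]acetylide | [Li]C#Cc1ccc(OCc2ccccc2)cc1 | intermediate
17 | 3-[4-(benzyloxy)phenyl]-N-methoxy-N-methylprop-2-ynamide | CON(C)C(=O)C#Cc1ccc(OCc2ccccc2)cc1 | intermediate
18 | lithium 3,5-bis(benzyloxy)-2-lithio-4-methoxy-6-[(2R)-1-methylpyrrolidin-2-yl]phenoxide | [Li]Oc1c([Li])c(OCc2ccccc2)c(OC)c(OCc2ccccc2)c1[C@H]1CCCN1C | intermediate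
19 | 1-{2,4-bis(benzyloxy)-6-hydroxy-3-methoxy-5-[(2R)-1-methylpyrrolidin-2-yl]phenyl}-3-[4-(benzyloxy)phenyl]prop-2-yn-1-one | Oc1c(C(=O)C#Cc2ccc(OCc3ccccc3)cc2)c(OCc2ccccc2)c(OC)c(OCc2ccccc2)c1[C@H]1CCCN1C | intermediate
20 | (2E)-1-{2,4-bis(benzyloxy)-6-hydroxy-3-methoxy-5-[(2R)-1-methylpyrrolidin-2-yl]phenyl}-3-[4-(benzyloxy)phenyl]-3-(diethylamino)prop-2-en-1-one | Oc1c(C(=O)/C=C(/N(CC)CC)c2ccc(OCc3ccccc3)cc2)c(OCc2ccccc2)c(OC)c(OCc2ccccc2)c1[C@H]1CCCN1C | intermediate
21 | 5,7-bis(benzyloxy)-2-[4-(benzyloxy)phenyl]-6-methoxy-8-[(2R)-1-methylpyrrolidin-2-yl]-4H-chromen-4-one | COc1c(OCc2ccccc2)c([C@H]2CCCN2C)c2oc(-c3ccc(OCc4ccccc4)cc3)cc(=O)c2c1OCc1ccccc1 | intermediate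
22 | 5,7-dihydroxy-2-(4-hydroxyphenyl)-6-methoxy-8-[(2R)-1-methylpyrrolidin-2-yl]-4H-chromen-4-one | COc1c(O)c([C@H]2CCCN2C)c2oc(-c3ccc(O)cc3)cc(=O)c2c1O | target

**Step count and risks**

Total step count: 12. Longest linear sequence: 11 steps (steps 1–8 and 10–12); step 9 prepares fragment 17.

The three steps most likely to fail, riskiest first:

Step 7. Facial selectivity may be poor if an open transition state steered by the two ortho ether oxygens competes with the sulfinyl-chelated chair. During the acid/silane stage the very electron-rich benzylic C2–N bond may ionize (loss of configuration or reductive ring opening), or a benzyl ether may be lost. The fallback builds the ring stepwise and closes it under basic conditions. It sets out from the (S)-sulfinyl aldimine F9, made by Ti(OEt)4-mediated condensation of 7 with (S)-2-methylpropane-2-sulfinamide. Indium-mediated allylation (allyl bromide, In powder, saturated aqueous NaBr/THF, rt) should give (S)-N-[(1R)-1-aryl-but-3-en-1-yl]-2-methylpropane-2-sulfinamide F1 by a chelated chair model, and its diastereomers can be separated. Hydroboration–oxidation (9-BBN, THF; then NaBO3·4H2O) should give the primary alcohol F2. Mesylation (MsCl, Et3N, CH2Cl2, 0 °C) gives the methanesulfonate F3. KOt-Bu in THF closes the ring by N-alkylation to the N-sulfinylpyrrolidine F4. A short acid treatment (TFA/H2O, Et3SiH, 0 °C, 20 min) removes the sulfinyl and 4-methoxybenzyl groups and comes back to the route at 13.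

Step 10. Acyl transfer to the di-ortho-substituted aryllithium may be slow or incomplete, with competing conjugate addition to the ynamide or proton quench of the dianion. The fallback reverses the polarity of the C–C bond formation. It sets out from 14. The same dianion 18 is quenched with the small electrophile DMF to give 2,4-bis(benzyloxy)-6-hydroxy-3-methoxy-5-[(2R)-1-methylpyrrolidin-2-yl]benzaldehyde F5. Addition of lithium acetylide 16 (2.2 equiv, THF, −78 °C) should give the propargylic alcohol F6 as a mixture of carbinol epimers. Oxidation with MnO2 (CH2Cl2, rt) comes back to the route at 19.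

Step 2. The hydroquinone may be re-oxidized to the quinone under the basic conditions, or a second formyl group may enter. The fallback formylates before the fourth oxygen is introduced. It sets out from 1. Ortho-formylation (MgCl2, Et3N, (CH2O)n, MeCN, 80 °C) should give 2,4-bis(benzyloxy)-6-hydroxybenzaldehyde F7. Elbs persulfate oxidation (K2S2O8, aqueous NaOH/pyridine, rt) oxygenates the carbon para to the phenol and gives potassium 2,6-bis(benzyloxy)-3-formyl-4-hydroxyphenyl sulfate F8. Hydrolysis (aqueous HCl, 60 °C) comes back to the route at 4.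

**Further compounds**

F1 | step 7 | (S)-N-[(1R)-1-{2,4-bis(benzyloxy)-5-bromo-3-methoxy-6-[(4-methoxybenzyl)oxy]phenyl}but-3-en-1-yl]-2-methylpropane-2-sulfinamide | COc1ccc(COc2c(Br)c(OCc3ccccc3)c(OC)c(OCc3ccccc3)c2[C@H](N[S@@](=O)C(C)(C)C)CC=C)cc1
F2 | step 7 | (S)-N-[(1R)-1-{2,4-bis(benzyloxy)-5-bromo-3-methoxy-6-[(4-methoxybenzyl)oxy]phenyl}-4-hydroxybutyl]-2-methylpropane-2-sulfinamide | COc1ccc(COc2c(Br)c(OCc3ccccc3)c(OC)c(OCc3ccccc3)c2[C@H](N[S@@](=O)C(C)(C)C)CCCO)cc1
F3 | step 7 | (4R)-4-{2,4-bis(benzyloxy)-5-bromo-3-methoxy-6-[(4-methoxybenzyl)oxy]phenyl}-4-{[(S)-tert-butylsulfinyl]amino}butyl methanesulfonate | COc1ccc(COc2c(Br)c(OCc3ccccc3)c(OC)c(OCc3ccccc3)c2[C@H](N[S@@](=O)C(C)(C)C)CCCOS(C)(=O)=O)cc1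
F4 | step 7 | (2R)-2-{2,4-bis(benzyloxy)-5-bromo-3-methoxy-6-[(4-methoxybenzyl)oxy]phenyl}-1-[(S)-tert-butylsulfinyl]pyrrolidine | COc1ccc(COc2c(Br)c(OCc3ccccc3)c(OC)c(OCc3ccccc3)c2[C@H]2CCCN2[S@@](=O)C(C)(C)C)cc1
F5 | step 10 | 2,4-bis(benzyloxy)-6-hydroxy-3-methoxy-5-[(2R)-1-methylpyrrolidin-2-yl]benzaldehyde | O=Cc1c(O)c([C@H]2CCCN2C)c(OCc2ccccc2)c(OC)c1OCc1ccccc1
F6 | step 10 | 1-{2,4-bis(benzyloxy)-6-hydroxy-3-methoxy-5-[(2R)-1-methylpyrrolidin-2-yl]phenyl}-3-[4-(benzyloxy)phenyl]prop-2-yn-1-ol (mixture of carbinol epimers) | OC(C#Cc1ccc(OCc2ccccc2)cc1)c1c(O)c([C@H]2CCCN2C)c(OCc2ccccc2)c(OC)c1OCc1ccccc1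
F7 | step 2 | 2,4-bis(benzyloxy)-6-hydroxybenzaldehyde | O=Cc1c(O)cc(OCc2ccccc2)cc1OCc1ccccc1
F8 | step 2 | potassium 2,6-bis(benzyloxy)-3-formyl-4-hydroxyphenyl sulfate | [K+].O=Cc1c(O)cc(OCc2ccccc2)c(OS([O-])(=O)=O)c1OCc1ccccc1
F9 | step 7 | (S)-N-[(E)-{2,4-bis(benzyloxy)-5-bromo-3-methoxy-6-[(4-methoxybenzyl)oxy]phenyl}methylidene]-2-methylpropane-2-sulfinamide | COc1ccc(COc2c(Br)c(OCc3ccccc3)c(OC)c(OCc3ccccc3)c2/C=N/[S@@](=O)C(C)(C)C)cc1
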